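## Retrosynthetic overview

1. The target is the (2R)-2-methylbutanoate of a 2-aryl-3-(hydroxymethyl)-4-(arylmethyl)oxolane, (2R,3S,4S), 2,3-trans and 3,4-cis. The ester C–O bond and the two phenol benzyl ethers are disconnected first.
2. Key disconnection is C3–C4 of the oxolane: 5-exo-trig closure of a C3 radical onto a styrene. The radical is released from a strained oxirane (C3 plus its CH2–O carbon) by Cp2TiCl (trivalent titanium). One operation gives the C–C bond, the ring, the C3 and C4 stereocentres, the free CH2OH and the CH2Ar group.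
3. Enabling feature: ring O1 lies between benzylic C2 and C5, so the precursor is a plain ether of a 1-aryl-2,3-epoxypropanol (C2, C3, CH2O) with a cinnamyl alcohol (C5, C4, CH2Ar). C3 carries an oxygenated carbon and C4 a benzylic carbon, which are exactly the oxirane and styrene termini. Only C2 must be pre-set.
4. Both halves come from one racemic aryl vinyl carbinol: Sharpless kinetic resolution gives the epoxy alcohol from the (R)-enantiomer, and the left-over (S)-alcohol is transposed to the (E)-cinnamyl bromide. A Williamson ether synthesis joins them.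
5. Ring order: benzene rings (purchased as O-benzylvanillin), then the temporary oxirane (step 2), then the oxolane (step 5), which is the only ring of the skeleton to be built and the last one closed.

Key step: step 5

Remark: (2R)-2-methylbutanoic acid of high enantiomeric purity is taken as a purchasable reagent; any minor enantiomer of the core then becomes a diastereomer of 9 and can be removed at that stage.

## Route

Step 1
Reactants: 1 4-(benzyloxy)-3-methoxybenzaldehyde; 2 vinylmagnesium bromide
Product: 3 rac-1-[4-(benzyloxy)-3-methoxyphenyl]prop-2-en-1-ol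
Conditions: THF, −78 → 0 °C; then H2O quench (neutral work-up)
Reagents that add atoms: none
Why: Grignard 1,2-addition of the vinyl nucleophile to the aryl aldehyde gives the racemic secondary allylic alcohol that feeds both halves of the precursor, so no stereocontrol is needed here.

Step 2
Reactants: 3 rac-1-[4-(benzyloxy)-3-methoxyphenyl]prop-2-en-1-ol
Product: 4 (S)-[4-(benzyloxy)-3-methoxyphenyl][(2R)-oxiran-2-yl]methanol
Conditions: Ti(OiPr)4 (0.15 equiv), L-(+)-diisopropyl tartrate (0.20 equiv), t-BuOOH (0.45 equiv, in isooctane), 4 Å MS, CH2Cl2, −20 °C; sat. aq Na2SO4, Celite filtration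
Reagents that add atoms: tert-butyl hydroperoxide, CC(C)(C)OO
Why: Sharpless kinetic resolution: with the L-(+)-tartrate the (R)-alcohol should be the fast enantiomer and is epoxidised erythro-selectively under catalyst control, which sets the carbinol centre that becomes C2 (it reads S in 4 only because the oxirane carbon now outranks the aryl group), while the sub-stoichiometric oxidant leaves the (S)-alcohol unreacted for use in step 3.

Step 3
Reactants: 3 rac-1-[4-(benzyloxy)-3-methoxyphenyl]prop-2-en-1-ol (the (S)-enriched alcohol recovered from step 2 serves equally)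
Product: 5 1-(benzyloxy)-4-[(1E)-3-bromoprop-1-en-1-yl]-2-methoxybenzene
Conditions: PBr3 (0.4 equiv), Et2O, −10 → 0 °C; cold aq NaHCO3 wash; used at once
Reagents that add atoms: phosphorus tribromide, BrP(Br)Br
Why: Activation of the benzylic and allylic alcohol ionises it to the p-alkoxy-stabilised 1-arylallyl cation, and bromide is captured at the terminus (allylic transposition, SN1′) to give the conjugated (E)-cinnamyl bromide, so the configuration of the input alcohol is irrelevant.

Step 4
Reactants: 4 (S)-[4-(benzyloxy)-3-methoxyphenyl][(2R)-oxiran-2-yl]methanol; 5 1-(benzyloxy)-4-[(1E)-3-bromoprop-1-en-1-yl]-2-methoxybenzene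
Product: 6 (2R)-2-[(S)-[4-(benzyloxy)-3-methoxyphenyl]({(2E)-3-[4-(benzyloxy)-3-methoxyphenyl]prop-2-en-1-yl}oxy)methyl]oxirane
Conditions: NaH (1.2 equiv, added last), Bu4NI (0.1 equiv), THF–DMF (5:1), −20 → 0 °C
Reagents that add atoms: none
Why: Williamson ether synthesis in which the alkoxide is generated in the presence of the reactive allylic bromide, so that SN2 O-alkylation outruns Payne rearrangement; the C–O bond at the stereocentre is not touched and its configuration is retained.

Step 5
Reactants: 6 (2R)-2-[(S)-[4-(benzyloxy)-3-methoxyphenyl]({(2E)-3-[4-(benzyloxy)-3-methoxyphenyl]prop-2-en-1-yl}oxy)methyl]oxirane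
Product: 7 [(2R,3S,4S)-2-[4-(benzyloxy)-3-methoxyphenyl]-4-{[4-(benzyloxy)-3-methoxyphenyl]methyl}oxolan-3-yl]methanol
Conditions: Cp2TiCl2 (2.5 equiv), Zn dust (5 equiv), THF, rt (green Cp2TiCl); added dropwise to 6 in THF (0.02 M), rt; then cold 1 M aq HCl, brief
Reagents that add atoms: none
Why: Cp2TiCl (trivalent titanium) transfers one electron to the oxirane, whose strain-driven homolytic C–O cleavage gives the more substituted β-titanoxy radical at C3; this radical adds to the tethered (E)-styrene to form the C3–C4 bond, and the benzylic radical so formed is reduced by a second Cp2TiCl and protonated on work-up, so that CH2OH and CH2Ar appear at the oxidation levels of the target. The closest known reaction type is the Nugent–RajanBabu reductive epoxide opening with 5-exo radical cyclisation, which is established for epoxy ethers carrying a cinnamyl acceptor. The oxolane closes in the 5-exo-trig mode, since 6-endo attack would forgo the benzylic radical. The oxirane carbon becomes a planar radical, so its configuration is erased, and the C2 centre from step 2 controls both new centres through a chair-like transition state with the C2 aryl group pseudo-equatorial: C3 is set trans to the aryl group and C4 is set with CH2Ar cis to the CH2O–Ti arm (the usual cis preference of 1-substituted 5-hexenyl radicals), which is the required (2R,3S,4S) array. The step needs opening toward C3 (secured by the secondary versus primary radical), cyclisation faster than reduction of the C3 radical (secured by the fast closure of a 3-oxa-5-hexenyl radical onto a styrene and by slow addition of the reagent) and survival of the benzylic ether at C2 (no acid until the brief cold quench).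

Step 6
Reactants: 7 [(2R,3S,4S)-2-[4-(benzyloxy)-3-methoxyphenyl]-4-{[4-(benzyloxy)-3-methoxyphenyl]methyl}oxolan-3-yl]methanol; 8 (2R)-2-methylbutanoic acid
Product: 9 [(2R,3S,4S)-2-[4-(benzyloxy)-3-methoxyphenyl]-4-{[4-(benzyloxy)-3-methoxyphenyl]methyl}oxolan-3-yl]methyl (2R)-2-methylbutanoate
Conditions: DCC (1.3 equiv), DMAP (0.1 equiv), CH2Cl2, 0 °C → rt
Reagents that add atoms: none
Why: Steglich esterification of the only free hydroxyl group (primary) under conditions too mild to enolise the α-branched acyl donor, so the (R)-centre of the acid should be carried through unchanged.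

Step 7
Reactants: 9 [(2R,3S,4S)-2-[4-(benzyloxy)-3-methoxyphenyl]-4-{[4-(benzyloxy)-3-methoxyphenyl]methyl}oxolan-3-yl]methyl (2R)-2-methylbutanoate
Product: 10 [(2R,3S,4S)-2-(4-hydroxy-3-methoxyphenyl)-4-[(4-hydroxy-3-methoxyphenyl)methyl]oxolan-3-yl]methyl (2R)-2-methylbutanoate (CNP0315069.1)
Conditions: H2 (1 atm), Pd/C (10%), EtOAc, rt; stopped when debenzylation is complete
Reagents that add atoms: none
Why: Catalytic hydrogenolysis should cleave the two aryl benzyl ethers much faster than the ring benzylic C2–O bond in a neutral, non-acidic solvent, leaving the ester, the oxolane and all four stereocentres untouched.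

## Compound list

1 | 4-(benzyloxy)-3-methoxybenzaldehyde | O=Cc1ccc(OCc2ccccc2)c(OC)c1 | starting material
2 | vinylmagnesium bromide | C=C[Mg]Br | starting material
3 | rac-1-[4-(benzyloxy)-3-methoxyphenyl]prop-2-en-1-ol | C=CC(O)c1ccc(OCc2ccccc2)c(OC)c1 | intermediate
4 | (S)-[4-(benzyloxy)-3-methoxyphenyl][(2R)-oxiran-2-yl]methanol | O[C@@H](c1ccc(OCc2ccccc2)c(OC)c1)[C@H]1CO1 | intermediate
5 | 1-(benzyloxy)-4-[(1E)-3-bromoprop-1-en-1-yl]-2-methoxybenzene | BrC/C=C/c1ccc(OCc2ccccc2)c(OC)c1 | intermediate
6 | (2R)-2-[(S)-[4-(benzyloxy)-3-methoxyphenyl]({(2E)-3-[4-(benzyloxy)-3-methoxyphenyl]prop-2-en-1-yl}oxy)methyl]oxirane | COc1cc(/C=C/CO[C@@H](c2ccc(OCc3ccccc3)c(OC)c2)[C@H]2CO2)ccc1OCc1ccccc1 | intermediate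
7 | [(2R,3S,4S)-2-[4-(benzyloxy)-3-methoxyphenyl]-4-{[4-(benzyloxy)-3-methoxyphenyl]methyl}oxolan-3-yl]methanol | OC[C@@H]1[C@H](Cc2ccc(OCc3ccccc3)c(OC)c2)CO[C@H]1c1ccc(OCc2ccccc2)c(OC)c1 | intermediate
8 | (2R)-2-methylbutanoic acid | CC[C@@H](C)C(=O)O | starting material
9 | [(2R,3S,4S)-2-[4-(benzyloxy)-3-methoxyphenyl]-4-{[4-(benzyloxy)-3-methoxyphenyl]methyl}oxolan-3-yl]methyl (2R)-2-methylbutanoate | CC[C@@H](C)C(=O)OC[C@@H]1[C@H](Cc2ccc(OCc3ccccc3)c(OC)c2)CO[C@H]1c1ccc(OCc2ccccc2)c(OC)c1 | intermediate
10 | [(2R,3S,4S)-2-(4-hydroxy-3-methoxyphenyl)-4-[(4-hydroxy-3-methoxyphenyl)methyl]oxolan-3-yl]methyl (2R)-2-methylbutanoate | CC[C@@H](C)C(=O)OC[C@@H]1[C@H](Cc2ccc(O)c(OC)c2)CO[C@H]1c1ccc(O)c(OC)c1 | target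

## Step count and risks

Total step count: 7. Longest linear sequence: 6 steps (steps 1, 2, 4, 5, 6, 7 from compound 1).

Steps most likely to fail:

**Step 5.** The 5-exo-trig closure may give incomplete cis control at C4, the C3 radical may be reduced before it cyclises (deoxygenation to the allyl ether), or the benzylic radical may dimerise. The fallback takes the C4 centre out of the radical step. It sets out from 4. O-Propargylation (propargyl bromide, NaH, THF, 0 °C) should give (2R)-2-[(S)-[4-(benzyloxy)-3-methoxyphenyl](prop-2-yn-1-yloxy)methyl]oxirane F1. Sonogashira coupling with purchased 1-(benzyloxy)-4-iodo-2-methoxybenzene (Pd(PPh3)2Cl2, CuI, Et3N, rt) should give the aryl alkyne (2R)-2-[(S)-[4-(benzyloxy)-3-methoxyphenyl]({3-[4-(benzyloxy)-3-methoxyphenyl]prop-2-yn-1-yl}oxy)methyl]oxirane F2. The same Cp2TiCl opening then closes 5-exo-dig, with the vinyl radical quenched by hydrogen abstraction from THF, to [(2R,3S)-2-[4-(benzyloxy)-3-methoxyphenyl]-4-{[4-(benzyloxy)-3-methoxyphenyl]methylidene}oxolan-3-yl]methanol F3, in which only C3 is new and is set trans to the C2 aryl group. Steglich esterification with 8 gives the (2R)-2-methylbutanoate of that alcohol F4. Hydrogenation over Pd/C in EtOAc is expected to add H2 to the exocyclic alkene from the face anti to the adjacent C3 acyloxymethyl group, placing CH2Ar cis to it, and to cleave the benzyl ethers in the same operation. The fallback comes back to the route at 10.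

**Step 4.** The alkoxide of 4 may undergo Payne rearrangement (oxirane migration toward the benzylic carbon) before O-alkylation, and the electron-rich bromide 5 may ionise and decompose. The fallback assembles the cinnamyl ether without pairing these two partners. It sets out from 4 and 1. Compound 4 is O-allylated under neutral conditions (allyl bromide, Ag2O, CH2Cl2, rt) to (2R)-2-[(S)-[4-(benzyloxy)-3-methoxyphenyl](prop-2-en-1-yloxy)methyl]oxirane F5. Compound 1 is methylenated (Ph3P=CH2 from Ph3PCH3Br and KOtBu, THF; Wittig reaction) to 1-(benzyloxy)-4-ethenyl-2-methoxybenzene F6. Olefin cross-metathesis of F5 with excess F6 (second-generation Grubbs catalyst, (H2IMes)(PCy3)Cl2Ru=CHPh, CH2Cl2, 40 °C) should give the (E)-cinnamyl ether. The fallback comes back to the route at 6.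

**Step 2.** The two enantiomers of 3 may not be discriminated well enough (low enantiomeric purity of 4 at useful conversion), or the electron-rich epoxy alcohol may be opened on the Lewis-acidic titanium tartrate. The fallback sets the carbinol centre by enzymatic acylation. It sets out from 3. Candida antarctica lipase B with vinyl acetate (toluene, rt) should acylate the (R)-alcohol to (1R)-1-[4-(benzyloxy)-3-methoxyphenyl]prop-2-en-1-yl acetate F7, while the (S)-alcohol again goes to step 3. Methanolysis (K2CO3, MeOH, 0 °C) gives (1R)-1-[4-(benzyloxy)-3-methoxyphenyl]prop-2-en-1-ol F8. Hydroxyl-directed epoxidation without a Lewis acid (mCPBA, NaHCO3, CH2Cl2, 0 °C) gives 4 together with its oxirane epimer (S)-[4-(benzyloxy)-3-methoxyphenyl][(2S)-oxiran-2-yl]methanol F9. The pair is used as such: step 4 converts F9 into the epimeric ether (2S)-2-[(S)-[4-(benzyloxy)-3-methoxyphenyl]({(2E)-3-[4-(benzyloxy)-3-methoxyphenyl]prop-2-en-1-yl}oxy)methyl]oxirane F10, and 6 and F10 give the same C3 radical in step 5. The fallback comes back to the route at 4, and the F9 branch converges at 7.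

## Further compounds

F1 | step 5 | (2R)-2-[(S)-[4-(benzyloxy)-3-methoxyphenyl](prop-2-yn-1-yloxy)methyl]oxirane | C#CCO[C@@H](c1ccc(OCc2ccccc2)c(OC)c1)[C@H]1CO1
F2 | step 5 | (2R)-2-[(S)-[4-(benzyloxy)-3-methoxyphenyl]({3-[4-(benzyloxy)-3-methoxyphenyl]prop-2-yn-1-yl}oxy)methyl]oxirane | COc1cc(C#CCO[C@@H](c2ccc(OCc3ccccc3)c(OC)c2)[C@H]2CO2)ccc1OCc1ccccc1
F3 | step 5 | [(2R,3S)-2-[4-(benzyloxy)-3-methoxyphenyl]-4-{[4-(benzyloxy)-3-methoxyphenyl]methylidene}oxolan-3-yl]methanol (alkene geometry not controlled) | OC[C@@H]1C(=Cc2ccc(OCc3ccccc3)c(OC)c2)CO[C@H]1c1ccc(OCc2ccccc2)c(OC)c1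
F4 | step 5 | [(2R,3S)-2-[4-(benzyloxy)-3-methoxyphenyl]-4-{[4-(benzyloxy)-3-methoxyphenyl]methylidene}oxolan-3-yl]methyl (2R)-2-methylbutanoate | CC[C@@H](C)C(=O)OC[C@@H]1C(=Cc2ccc(OCc3ccccc3)c(OC)c2)CO[C@H]1c1ccc(OCc2ccccc2)c(OC)c1
F5 | step 4 | (2R)-2-[(S)-[4-(benzyloxy)-3-methoxyphenyl](prop-2-en-1-yloxy)methyl]oxirane | C=CCO[C@@H](c1ccc(OCc2ccccc2)c(OC)c1)[C@H]1CO1
F6 | step 4 | 1-(benzyloxy)-4-ethenyl-2-methoxybenzene | C=Cc1ccc(OCc2ccccc2)c(OC)c1
F7 | step 2 | (1R)-1-[4-(benzyloxy)-3-methoxyphenyl]prop-2-en-1-yl acetate | CC(=O)O[C@H](C=C)c1ccc(OCc2ccccc2)c(OC)c1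
F8 | step 2 | (1R)-1-[4-(benzyloxy)-3-methoxyphenyl]prop-2-en-1-ol | C=C[C@@H](O)c1ccc(OCc2ccccc2)c(OC)c1
F9 | step 2 | (S)-[4-(benzyloxy)-3-methoxyphenyl][(2S)-oxiran-2-yl]methanol | O[C@@H](c1ccc(OCc2ccccc2)c(OC)c1)[C@@H]1CO1
F10 | step 2 | (2S)-2-[(S)-[4-(benzyloxy)-3-methoxyphenyl]({(2E)-3-[4-(benzyloxy)-3-methoxyphenyl]prop-2-en-1-yl}oxy)methyl]oxirane | COc1cc(/C=C/CO[C@@H](c2ccc(OCc3ccccc3)c(OC)c2)[C@@H]2CO2)ccc1OCc1ccccc1
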